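**Retrosynthetic overview**
- The target comes from dibenzyl ether 21 by hydrogenolysis. The 18-membered ring of 21 is opened at the ring B aryl–CH2 bond of the CH2CH2 bridge between ring B (the meta-linked aryloxy ring) and ring C (the ring with OH ortho to a diaryl ether oxygen). This sp2–sp3 bond is unhindered and lies far from the crowded OMe/OAr/CH2/OH ring A, and it gives the seco bromo styrene 19.
- 19 comes from methylenation of a ring C aldehyde; the ring A–ring D CH2CH2 bridge comes from Wittig olefination of ring A phosphonium salt 9 with ring C–ring D aldehyde 14, followed by diimide reduction.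
- The ring A–ring B ether is made by SNAr of 3-bromophenol on an ortho-fluoro benzaldehyde. The formyl group is installed by directed ortho-metalation before the bromoarene is present, because organolithium chemistry would not tolerate the aryl bromide.
- The ring C–ring D ether is made by SNAr of 4-fluorobenzaldehyde with acetal-masked 4-O-benzyl protocatechualdehyde.
- All four benzene rings are bought; the only ring formed is the macrocycle, in the penultimate step.

Key step: step 13

Remark: the Wittig olefination in step 9 is expected to give an E/Z mixture; it is carried on unseparated because step 10 removes the double bond, so the SMILES of 16 leaves the geometry open.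

**Route**

Step 1
Reactants: 1 3-fluoro-4-methoxyphenol
Product: 2 4-(benzyloxy)-2-fluoro-1-methoxybenzene
Conditions: BnBr, K2CO3, DMF, rt
Reagents that add atoms: benzyl bromide, BrCc1ccccc1
Why: Williamson ether synthesis on the phenoxide should proceed cleanly, as no other nucleophilic site is present.

Step 2
Reactants: 2 4-(benzyloxy)-2-fluoro-1-methoxybenzene
Product: 5 6-(benzyloxy)-2-fluoro-3-methoxybenzaldehyde, via aryllithium 3 (not isolated), via lithium hemiaminolate 4 (not isolated)
Conditions: LiN(iPr)2, THF, −78 °C; DMF, −78 to 0 °C; aq HCl work-up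
Reagents that add atoms: N,N-dimethylformamide, CN(C)C=O
Why: Directed ortho-metalation: the ring hydrogen flanked by F and OBn is the most acidic position, the amide base at −78 °C should remove it without touching the benzylic CH2 or expelling LiF, and DMF formylates the aryllithium.

Step 3
Reactants: 5 6-(benzyloxy)-2-fluoro-3-methoxybenzaldehyde; 6 3-bromophenol
Product: 7 6-(benzyloxy)-2-(3-bromophenoxy)-3-methoxybenzaldehyde
Conditions: K2CO3, DMA, 130 °C
Reagents that add atoms: none
Why: Nucleophilic aromatic substitution (SNAr): the ortho-formyl group stabilises the Meisenheimer adduct and fluoride is the leaving group, while the unactivated aryl bromide of the phenoxide stays inert.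

Step 4
Reactants: 7 6-(benzyloxy)-2-(3-bromophenoxy)-3-methoxybenzaldehyde
Product: 8 [6-(benzyloxy)-2-(3-bromophenoxy)-3-methoxyphenyl]methanol
Conditions: NaBH4, MeOH/THF, 0 °C
Reagents that add atoms: none
Why: Borohydride reduction of an aryl aldehyde, which leaves the aryl bromide and the ethers untouched.

Step 5
Reactants: 8 [6-(benzyloxy)-2-(3-bromophenoxy)-3-methoxyphenyl]methanol
Product: 9 {[6-(benzyloxy)-2-(3-bromophenoxy)-3-methoxyphenyl]methyl}triphenylphosphonium bromide
Conditions: PPh3·HBr, MeCN, reflux
Reagents that add atoms: triphenylphosphine hydrobromide, [Br-].c1ccc(cc1)[PH+](c1ccccc1)c1ccccc1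
Why: Direct phosphonium salt formation: the electron-rich 2,6-dioxygenated benzylic alcohol ionises readily under the mild acid and is captured by PPh3, while the benzyl and diaryl ethers are stable to this weak acid.

Step 6
Reactants: 10 3,4-dihydroxybenzaldehyde
Product: 11 4-(benzyloxy)-3-hydroxybenzaldehyde
Conditions: BnBr (1.0 equiv), NaHCO3, NaI (cat.), DMF, 40 °C
Reagents that add atoms: benzyl bromide, BrCc1ccccc1
Why: Regioselective Williamson alkylation: the 4-OH para to the formyl group is the more acidic phenol and is the one deprotonated by the weak base.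

Step 7
Reactants: 11 4-(benzyloxy)-3-hydroxybenzaldehyde
Product: 12 2-(benzyloxy)-5-(1,3-dioxolan-2-yl)phenol
Conditions: HOCH2CH2OH, TsOH·H2O (cat.), toluene, Dean–Stark, reflux
Reagents that add atoms: ethylene glycol, OCCO
Why: Acid-catalysed acetalisation driven by azeotropic water removal masks the ring C aldehyde so that it can be told apart from the ring D aldehyde introduced next.

Step 8
Reactants: 12 2-(benzyloxy)-5-(1,3-dioxolan-2-yl)phenol; 13 4-fluorobenzaldehyde
Product: 14 4-[2-(benzyloxy)-5-(1,3-dioxolan-2-yl)phenoxy]benzaldehyde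
Conditions: K2CO3, DMF, 120 °C
Reagents that add atoms: none
Why: SNAr of the phenoxide on the para-formyl-activated aryl fluoride; the acetal is stable to the basic medium.

Step 9
Reactants: 9 {[6-(benzyloxy)-2-(3-bromophenoxy)-3-methoxyphenyl]methyl}triphenylphosphonium bromide; 14 4-[2-(benzyloxy)-5-(1,3-dioxolan-2-yl)phenoxy]benzaldehyde
Product: 16 stilbene acetal 2-{4-(benzyloxy)-3-[4-(2-{6-(benzyloxy)-2-(3-bromophenoxy)-3-methoxyphenyl}ethenyl)phenoxy]phenyl}-1,3-dioxolane (E/Z mixture), via phosphonium ylide 15 (not isolated)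
Conditions: KOtBu, THF, 0 °C; then 14, 0 °C to rt
Reagents that add atoms: none
Why: Wittig olefination of a non-enolisable aryl aldehyde with a semi-stabilised benzylic ylide forms the ring A–ring D two-carbon link; the E/Z ratio is irrelevant.

Step 10
Reactants: 16 stilbene acetal (E/Z mixture)
Product: 17 2-{4-(benzyloxy)-3-[4-(2-{6-(benzyloxy)-2-(3-bromophenoxy)-3-methoxyphenyl}ethyl)phenoxy]phenyl}-1,3-dioxolane
Conditions: 2-nitrobenzenesulfonyl hydrazide (NBSH, excess, in portions), Et3N, THF, rt
Reagents that add atoms: none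
Why: Diimide reduction: concerted syn transfer of H2 from HN=NH saturates the stilbene without hydrogenolysis of C–Br or O–benzyl bonds, and the basic, non-aqueous generation of diimide spares the acid-labile acetal.

Step 11
Reactants: 17 bibenzyl acetal
Product: 18 4-(benzyloxy)-3-[4-(2-{6-(benzyloxy)-2-(3-bromophenoxy)-3-methoxyphenyl}ethyl)phenoxy]benzaldehyde
Conditions: 1 M HCl, THF, rt
Reagents that add atoms: water, O
Why: Acid-catalysed acetal hydrolysis of an electron-rich aryl dioxolane is fast under conditions that leave benzyl and diaryl ethers intact.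

Step 12
Reactants: 18 bibenzyl aldehyde
Product: 19 seco bromo styrene 1-(benzyloxy)-2-[4-(2-{6-(benzyloxy)-2-(3-bromophenoxy)-3-methoxyphenyl}ethyl)phenoxy]-4-ethenylbenzene
Conditions: Ph3PCH3Br, KOtBu, THF, 0 °C to rt
Reagents that add atoms: methyltriphenylphosphonium bromide, [Br-].C[P+](c1ccccc1)(c1ccccc1)c1ccccc1
Why: Wittig methylenation of the aryl aldehyde with the non-stabilised ylide, to which the aryl bromide is inert.

Step 13
Reactants: 19 seco bromo styrene
Product: 21 dibenzyl ether of the target macrocycle, via B-alkyl-9-BBN borane 20 (not isolated)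
Conditions: 9-BBN dimer, THF, rt; then syringe-pump addition to PdCl2(dppf) (cat.), AsPh3, Cs2CO3, THF/DMF/H2O, 60 °C, final concentration about 2 mM
Reagents that add atoms: none
Why: Bulky 9-BBN adds anti-Markovnikov to the ring C styrene and places boron on the terminal carbon; zerovalent palladium formed from PdCl2(dppf) then inserts into the ring B C–Br bond, the carbonate-activated primary alkylborane transmetalates, and reductive elimination forms the ring B aryl–CH2 bond. The closest known reaction type is the intramolecular B-alkyl Suzuki–Miyaura macrocyclization used for large carbocycles and cyclophanes. The 18-membered ring is closed end-to-end by this intramolecular sp2–sp3 coupling, and no stereocenter is created. The step needs ring closure to outrun intermolecular coupling, protodeboronation and β-hydride elimination: slow addition into a dilute catalyst solution keeps the borane concentration low, the ortho-linked tetrasubstituted ring A folds the chain so that the two ends can meet, the reacting bromide is meta to the ether oxygen and unhindered, and the wide bite angle of dppf speeds reductive elimination from the alkylpalladium.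

Step 14
Reactants: 21 dibenzyl ether of the target macrocycle
Product: 22 CNP0179896.0 (target)
Conditions: H2 (1 atm), Pd/C, EtOAc/MeOH, rt
Reagents that add atoms: none
Why: Catalytic hydrogenolysis cleaves both benzyl ethers, while the diaryl ethers, the methyl ether and the saturated bridges are inert.

**Compound list**
1 | 3-fluoro-4-methoxyphenol | COc1ccc(O)cc1F | starting material
2 | 4-(benzyloxy)-2-fluoro-1-methoxybenzene | COc1ccc(OCc2ccccc2)cc1F | intermediate
3 | [6-(benzyloxy)-2-fluoro-3-methoxyphenyl]lithium | COc1ccc(OCc2ccccc2)c([Li])c1F | intermediate (not isolated)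
4 | lithium [6-(benzyloxy)-2-fluoro-3-methoxyphenyl](dimethylamino)methanolate (racemic, transient) | COc1ccc(OCc2ccccc2)c(C(O[Li])N(C)C)c1F | intermediate (not isolated)
5 | 6-(benzyloxy)-2-fluoro-3-methoxybenzaldehyde | COc1ccc(OCc2ccccc2)c(C=O)c1F | intermediate
6 | 3-bromophenol | Oc1cccc(Br)c1 | starting material
7 | 6-(benzyloxy)-2-(3-bromophenoxy)-3-methoxybenzaldehyde | COc1ccc(OCc2ccccc2)c(C=O)c1Oc1cccc(Br)c1 | intermediate
8 | [6-(benzyloxy)-2-(3-bromophenoxy)-3-methoxyphenyl]methanol | COc1ccc(OCc2ccccc2)c(CO)c1Oc1cccc(Br)c1 | intermediate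
9 | {[6-(benzyloxy)-2-(3-bromophenoxy)-3-methoxyphenyl]methyl}triphenylphosphonium bromide | COc1ccc(OCc2ccccc2)c(C[P+](c2ccccc2)(c2ccccc2)c2ccccc2)c1Oc1cccc(Br)c1.[Br-] | intermediate
10 | 3,4-dihydroxybenzaldehyde | O=Cc1ccc(O)c(O)c1 | starting material
11 | 4-(benzyloxy)-3-hydroxybenzaldehyde | O=Cc1ccc(OCc2ccccc2)c(O)c1 | intermediate
12 | 2-(benzyloxy)-5-(1,3-dioxolan-2-yl)phenol | Oc1cc(C2OCCO2)ccc1OCc1ccccc1 | intermediate
13 | 4-fluorobenzaldehyde | O=Cc1ccc(F)cc1 | starting material
14 | 4-[2-(benzyloxy)-5-(1,3-dioxolan-2-yl)phenoxy]benzaldehyde | O=Cc1ccc(Oc2cc(C3OCCO3)ccc2OCc2ccccc2)cc1 | intermediate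
15 | [6-(benzyloxy)-2-(3-bromophenoxy)-3-methoxybenzylidene]triphenylphosphorane | COc1ccc(OCc2ccccc2)c(C=P(c2ccccc2)(c2ccccc2)c2ccccc2)c1Oc1cccc(Br)c1 | intermediate (not isolated)
16 | 2-{4-(benzyloxy)-3-[4-(2-{6-(benzyloxy)-2-(3-bromophenoxy)-3-methoxyphenyl}ethenyl)phenoxy]phenyl}-1,3-dioxolane, E/Z mixture | COc1ccc(OCc2ccccc2)c(C=Cc2ccc(Oc3cc(C4OCCO4)ccc3OCc3ccccc3)cc2)c1Oc1cccc(Br)c1 | intermediate
17 | 2-{4-(benzyloxy)-3-[4-(2-{6-(benzyloxy)-2-(3-bromophenoxy)-3-methoxyphenyl}ethyl)phenoxy]phenyl}-1,3-dioxolane | COc1ccc(OCc2ccccc2)c(CCc2ccc(Oc3cc(C4OCCO4)ccc3OCc3ccccc3)cc2)c1Oc1cccc(Br)c1 | intermediate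
18 | 4-(benzyloxy)-3-[4-(2-{6-(benzyloxy)-2-(3-bromophenoxy)-3-methoxyphenyl}ethyl)phenoxy]benzaldehyde | COc1ccc(OCc2ccccc2)c(CCc2ccc(Oc3cc(C=O)ccc3OCc3ccccc3)cc2)c1Oc1cccc(Br)c1 | intermediate
19 | 1-(benzyloxy)-2-[4-(2-{6-(benzyloxy)-2-(3-bromophenoxy)-3-methoxyphenyl}ethyl)phenoxy]-4-ethenylbenzene (seco bromo styrene) | COc1ccc(OCc2ccccc2)c(CCc2ccc(Oc3cc(C=C)ccc3OCc3ccccc3)cc2)c1Oc1cccc(Br)c1 | intermediate
20 | B-alkyl-9-BBN adduct of 19 (boron on the terminal carbon of the former vinyl group) | COc1ccc(OCc2ccccc2)c(CCc2ccc(Oc3cc(CCB4C5CCCC4CCC5)ccc3OCc3ccccc3)cc2)c1Oc1cccc(Br)c1 | intermediate (not isolated)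
21 | dibenzyl ether of the target macrocycle | COc1ccc(OCc3ccccc3)c2c1Oc1cccc(c1)CCc1ccc(OCc3ccccc3)c(c1)Oc1ccc(cc1)CC2 | intermediate
22 | CNP0179896.0 | COc1ccc(O)c2c1Oc1cccc(c1)CCc1ccc(O)c(c1)Oc1ccc(cc1)CC2 | target

**Summary**
Total step count: 14. Longest linear sequence: 11 steps (steps 1–5 and 9–14, from 3-fluoro-4-methoxyphenol); the ring C–ring D branch (steps 6–8) joins at step 9.

Steps most likely to fail:

1. Step 13 (macrocyclization). Intermolecular coupling to dimers and oligomers, protodeboronation of the alkylborane, or β-hydride elimination from the alkylpalladium may outrun the slow 18-membered closure. Fallback: the same ring B aryl–carbon bond would be made from 19 without an organoboron partner by an intramolecular Mizoroki–Heck reaction (Pd(OAc)2, P(o-tol)3, K2CO3, DMF, 100 °C, high dilution), which should give the macrocyclic (E)-stilbene dibenzyl ether F1. Hydrogenation over Pd/C (H2, EtOAc/MeOH) would then saturate the stilbene and cleave both benzyl ethers in one operation, and the route is rejoined at target 22.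

2. Step 3 (ring A–ring B ether). Fluoride displacement on the electron-rich, doubly flanked ring may be sluggish, and the aldehyde may degrade under the base and temperature needed to force it. Fallback: setting out from 5, the formyl group would be changed into the linear, base-stable cyano activator (I2, aq NH3, THF, rt) to give 6-(benzyloxy)-2-fluoro-3-methoxybenzonitrile F2. SNAr with 3-bromophenol 6 (K2CO3, DMF, 110 °C) should give 6-(benzyloxy)-2-(3-bromophenoxy)-3-methoxybenzonitrile F3, and half-reduction with iBu2AlH (toluene, −78 °C, then aq HCl) would return the route at aldehyde 7.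

3. Step 10 (diimide reduction). Disproportionation of diimide may outpace hydrogen transfer to the hindered, twisted stilbene at room temperature, leaving incomplete saturation; more forcing aqueous conditions would cost the acetal. Fallback: setting out from 16, the acetal would be removed first (1 M HCl, THF) to give the stilbene aldehyde F4, and the aldehyde reduced (NaBH4, MeOH) to the stilbene benzylic alcohol F5. This substrate tolerates classical hot diimide generation (TsNHNH2, NaOAc, DME/H2O, reflux), which should give the bibenzyl benzylic alcohol F6. Oxidation with MnO2 (CH2Cl2, rt) rejoins the route at aldehyde 18.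

**Further compounds**
F1 | step 13 | macrocyclic (E)-stilbene dibenzyl ether (ring B–CH=CH–ring C) | COc1ccc(OCc3ccccc3)c2c1Oc1cccc(c1)/C=C/c1ccc(OCc3ccccc3)c(c1)Oc1ccc(cc1)CC2
F2 | step 3 | 6-(benzyloxy)-2-fluoro-3-methoxybenzonitrile | COc1ccc(OCc2ccccc2)c(C#N)c1F
F3 | step 3 | 6-(benzyloxy)-2-(3-bromophenoxy)-3-methoxybenzonitrile | COc1ccc(OCc2ccccc2)c(C#N)c1Oc1cccc(Br)c1
F4 | step 10 | 4-(benzyloxy)-3-[4-(2-{6-(benzyloxy)-2-(3-bromophenoxy)-3-methoxyphenyl}ethenyl)phenoxy]benzaldehyde, E/Z mixture | COc1ccc(OCc2ccccc2)c(C=Cc2ccc(Oc3cc(C=O)ccc3OCc3ccccc3)cc2)c1Oc1cccc(Br)c1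
F5 | step 10 | {4-(benzyloxy)-3-[4-(2-{6-(benzyloxy)-2-(3-bromophenoxy)-3-methoxyphenyl}ethenyl)phenoxy]phenyl}methanol, E/Z mixture | COc1ccc(OCc2ccccc2)c(C=Cc2ccc(Oc3cc(CO)ccc3OCc3ccccc3)cc2)c1Oc1cccc(Br)c1
F6 | step 10 | {4-(benzyloxy)-3-[4-(2-{6-(benzyloxy)-2-(3-bromophenoxy)-3-methoxyphenyl}ethyl)phenoxy]phenyl}methanol | COc1ccc(OCc2ccccc2)c(CCc2ccc(Oc3cc(CO)ccc3OCc3ccccc3)cc2)c1Oc1cccc(Br)c1
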